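Substrate falling one way by first order with a constant rate constant cannot give the dawn run. Its first reading gives 0.945 /h, at which substrate would stand at 0.00787% after 10.0 h, yet the reading there is 4.0%.

in all of them: substrate 10 mM
- dawn: enzyme 0.02 mol%; run made earlier
- flask: enzyme 0.01 mol%

dawn run (percent of the substrate charged)

| time / h | product / % | substrate / % |
|---|---|---|
| 0.833 | 56.1 | 45.5 |
| 1.33 | 72.6 | 27.0 |
| 2.00 | 83.9 | 15.0 |
| 4.00 | 94.4 | 7.4 |
| 6.00 | 96.3 | 3.9 |
| 10.0 | 99.7 | 4.0 |

(standard deviation of a reading: 1 percentage point)

- no earlier run changes the charge of enzyme; that part of a forecast is a guess

* factor on the rate of making product when 20% of the substrate are converted if enzyme is charged twice over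
* factor on the rate when 20% of the substrate are converted if enzyme is charged at 0.1 mol% instead

A reaction running back to an equilibrium would level off as well, and the dawn readings do not prove that the enzyme dies. My own reckoning assumes that it does, by a first-order step while it works. At each moment ln(c_substrate) falls in proportion to c_enzyme, and c_enzyme falls in proportion to itself. Dividing the two rates removes time, so the logarithm of substrate charged over c_substrate grows in step with the share of enzyme lost. The last two dawn readings of substrate average 3.95%, which gives 3.23. Call this the reach of a charge, the logarithm of substrate charged over substrate left once the enzyme has gone. The share of enzyme lost at a given conversion is then the logarithm reached so far divided by the reach.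

If rate is proportional to enzyme, which no run tests, reach goes with the charge: 1.62 for the flask at 0.01 mol% and 16.2 at 0.1 mol%. At 20% conversion c_substrate is equal in the flasks compared, so their rates compare as their living enzyme. The share lost there is 13.8% in the flask, 6.91% at 0.02 mol% and 1.38% at 0.1 mol%. Charge times living share gives me 2.16 and 11.4.

The forecast says 2 and 10, holding that “any decay adds only a few percent in favour of higher loading”; my second factor is larger than its.

The simulation gives 2.22 and 12.0.

    substrate + enzyme → product + enzyme, rate k1*[substrate]*[enzyme]/(1 + ([substrate]/Km1)) (10.0 mM, k = 9.70 × 10⁵ /M/h)
    enzyme → spent catalyst (k = 0.420 /h)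

In the flask the enzyme's half-life of 1.65 h is longer than the 1.16 h by which half of the turnover of substrate is done, but by a factor of 1.42, and at 20% conversion 18.3% of the catalyst is spent catalyst against my 13.8%. The flask ends at 2.00 d with 21.7% substrate against the 19.9% its reach gave, and at 0.1 mol% the same rule gave 1.38% where the simulated share of spent catalyst is 1.83%.

(The runs are calculated with constants of no real substance; noise was put on by code.)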